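The readings are calculated with constants of no real substance, and the scatter is random.

No rate constant comes with this flask, so the examiner asks which constant its readings can give. Monday's run is this same flask, followed so far.

| setting | Monday's | flask |
|---|---|---|
| E | 0.10 M | 0.10 M |
| X | 0.050 M | 0.0500 M |
| Z | 4.7 mM | 4.7 mM |
| remark | the very flask that is asked about, followed so far |  |
| time |  | 6.0 h |

Monday's run (percent of the E charged)

| time / h | D / % | E / % |
|---|---|---|
| 0.200 | 0 | 99.1 |
| 0.333 | 2.1 | 99.2 |
| 0.500 | 3.5 | 97.8 |
| 0.833 | 4.2 | 95.4 |
| 1.33 | 4.6 | 95.4 |
| 2.50 | 7.9 | 87.1 |

(standard deviation of a reading: 1 percentage point)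

- the average divides the monomer in chains by the number of chains, living and dead together; two radicals that join make one chain
- the earlier runs do not show the number of chains; that part of a forecast is a guess

- average number of monomer units in a chain (living and dead chains, two that joined counted as one) at 6.0 h
- part of the E that has reacted at 6.0 h

"Which concentration sets the order of the loss of E?" E itself, I answer, if its partners hold nearly steady. Each hour then takes the same fraction of what is left, a pseudo-first-order loss.

"Your constant?" The last reading leaves 87.1% of E at 2.50 h, which gives 0.0552 /h. This is the loss constant, the logarithm of the fraction of E left, sign turned, per hour.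

"Why that reading?" It has lost 12.9%, against a scatter of 1 percentage point. The reading at 0.833 h has lost 4.60%.

"And at the asked time?" By my constant the fraction left is 71.8%, so my estimate is that 28.2% has reacted.

"The weak spot?" Steadiness is my assumption. Also, the reading at 2.50 h puts D at 7.9%, less than E has lost, so some E appears to go elsewhere. My constant counts both roads.

"And dp?" The readings show no number of chains, so I commit to none.

The forecast says 21%, from 15% to 30%, and dp 12, from 3 to 45. Its first step differs from mine: "Averaging D gained and E lost". That gives it 0.04 per hour against my 0.0552 /h.

The flask gives 25.7% reacted, against my 28.2%, and dp 37.4, against the forecast's 12.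

    Z → 2 G (k = 0.0180 /h)
    E + G → J + D (k = 1.90 × 10⁷ /M/h)
    E + J → D + J, rate k3*[J]*[E] (k = 5.70 × 10⁵ /M/h)
    2 J → L (k = 6.70 × 10⁶ /M/s)
    X + E → Q (k = 0.320 /M/h)

The neighbour flask is charged with 0.085 M of X, all else as in this flask. The step X + E → Q adds 0.32 /M/h times the concentration of X to the loss constant. Reckoned on the charges, the extra X adds 0.0112 /h to my 0.0552 /h, giving 0.0664 /h. For 6.0 h that estimate leaves 67.1% of E, so it puts 32.9% as reacted. The neighbour flask gives 30.1% reacted and dp 36.4. At 6.00 h the neighbour's D stands at 17.5% against 18.0% in this flask, and the neighbour's Q at 12.6% against 7.64%.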